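## Retrosynthetic overview

1. Target 14 ⇒ Yamaguchi angeloylation of allylic alcohol 13. The seven-membered ring of 13 ⇒ ring-closing metathesis (C-8=C-9) of diene 12.
2. 12 ⇒ neopentylic aldehyde 11 (C-10) plus a vinylzinc reagent under catalyst control. 11 ⇒ acetal anisoate 10 ⇒ diol 9, whose C-6 carbinol comes from chelation-controlled methallylation of a β-hydroxy aldehyde.
3. The β-hydroxy aldehyde ⇒ cyclopentane-fused β-lactone 7, which already holds C-1 (quaternary), C-4 (tertiary carbinol) and C-5.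
4. Key disconnection of 7: the C-1–C-2 bond joins the β-carbon of enal 3 (as a carbene-bound homoenolate) to the β-carbon of isopropyl vinyl ketone 4. C-5–C-4 aldol closure and lactonisation follow in the same flask.
5. Ring order: five-membered ring first (step 2), seven-membered ring second (step 7). Enal 3 comes from 1,1-dimethoxyacetone by Wittig olefination.

Assumption: locants C-1 to C-10 are daucane locants (C-1 quaternary methyl carbon, C-4 isopropyl carbinol, C-5 ring-fusion CH, C-6 anisoate carbon, C-8=C-9 alkene, C-10 angelate carbon).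
Assumption: the (5aS,10bR) triazolium is taken as the enantiomer that gives the 2S lactone 7; if the facial sense proves opposite, its (5aR,10bS) antipode is used instead.

## Route

Step 1
Reactants: 1 1,1-dimethoxypropan-2-one; 2 (triphenylphosphoranylidene)acetaldehyde
Product: 3 (2E)-4,4-dimethoxy-3-methylbut-2-enal
Conditions: 1 (2 equiv), toluene, 100 °C; E isomer by distillation
Reagents that add atoms: none
Why: Wittig olefination of the dialkoxy-activated ketone with the stabilised formyl ylide gives the conjugated enal, mainly as the E isomer (CHO trans to the bulkier dimethoxymethyl group), and excess ketone suppresses a second olefination.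

Step 2
Reactants: 3 (2E)-4,4-dimethoxy-3-methylbut-2-enal; 4 4-methylpent-1-en-3-one
Product: 7 (1R,2S,5R)-2-(dimethoxymethyl)-2-methyl-5-(propan-2-yl)-6-oxabicyclo[3.2.0]heptan-7-one, via carbene-bound homoenolate 5 (not isolated), via acyl azolium alkoxide 6 (not isolated)
Conditions: (5aS,10bR)-2-mesityl-5a,10b-dihydro-4H,6H-indeno[2,1-b][1,2,4]triazolo[4,3-d][1,4]oxazin-2-ium chloride (10 mol %), DBU (15 mol %), 4 Å MS, THF, 40 °C, 4 (1.5 equiv) added over 6 h
Reagents that add atoms: none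
Why: Proposed new method: this is the NHC-catalysed homoenolate annulation of enals with enones (Nair–Bode cyclopentannulation), extended to a β,β-disubstituted enal and an alkyl vinyl ketone; the carbene makes the enal β-carbon C-1 nucleophilic (5), it adds to the unhindered CH2 terminus of 4 to create the quaternary centre with the chiral carbene selecting the face, the azolium enol then closes the ring by aldol addition to the isopropyl ketone (6), only the aldolate with O cis to the acyl azolium can lactonise (fixing C-4 relative to C-5), and the acyl group settles trans to the larger dimethoxymethyl group (fixing C-5 relative to C-1).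

Step 3
Reactants: 7 (1R,2S,5R)-2-(dimethoxymethyl)-2-methyl-5-(propan-2-yl)-6-oxabicyclo[3.2.0]heptan-7-one
Product: 9 (1S)-1-[(1S,2S,5R)-2-(dimethoxymethyl)-5-hydroxy-2-methyl-5-(propan-2-yl)cyclopentyl]-3-methylbut-3-en-1-ol, via β-hydroxy aldehyde 8 (not isolated)
Conditions: iBu2AlH (1.05 equiv), CH2Cl2, −78 °C; then 2-methylallylmagnesium chloride (3 equiv), −78 → −20 °C; aq. KNaC4H4O6
Reagents that add atoms: 2-methylallylmagnesium chloride, CC(=C)C[Mg]Cl
Why: One-pot partial lactone reduction and Grignard addition: the aluminium lactolate opens on warming to the β-aluminoxy aldehyde 8, and Cram-chelate addition to its six-membered O–Al–O chelate occurs on the face anti to quaternary C-1 (syn to H-5), which sets C-6 as S.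

Step 4
Reactants: 9 (1S)-1-[(1S,2S,5R)-2-(dimethoxymethyl)-5-hydroxy-2-methyl-5-(propan-2-yl)cyclopentyl]-3-methylbut-3-en-1-ol
Product: 10 (1S)-1-[(1S,2S,5R)-2-(dimethoxymethyl)-5-hydroxy-2-methyl-5-(propan-2-yl)cyclopentyl]-3-methylbut-3-en-1-yl 4-methoxybenzoate
Conditions: 4-MeOC6H4COCl (1.5 equiv), Et3N, 4-(dimethylamino)pyridine (0.2 equiv), CH2Cl2, 0 → 40 °C
Reagents that add atoms: 4-methoxybenzoyl chloride, COc1ccc(cc1)C(Cl)=O
Why: Acyl chloride esterification with nucleophilic catalysis acylates the only secondary hydroxyl (C-10 is still masked as the acetal and the tertiary C-4 alcohol is inert), so the anisoate is placed on C-6 without ambiguity.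

Step 5
Reactants: 10 (1S)-1-[(1S,2S,5R)-2-(dimethoxymethyl)-5-hydroxy-2-methyl-5-(propan-2-yl)cyclopentyl]-3-methylbut-3-en-1-yl 4-methoxybenzoate
Product: 11 (1S)-1-[(1S,2R,5S)-5-formyl-2-hydroxy-5-methyl-2-(propan-2-yl)cyclopentyl]-3-methylbut-3-en-1-yl 4-methoxybenzoate
Conditions: TsOH·H2O (0.2 equiv), acetone/H2O 10:1, 40 °C
Reagents that add atoms: water, O
Why: Acid-catalysed acetal hydrolysis unmasks the non-enolisable C-10 aldehyde, which cannot form a hemiacetal with the C-4 hydroxyl because the two are trans on the cyclopentane; no stereocentre is touched.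

Step 6
Reactants: 11 (1S)-1-[(1S,2R,5S)-5-formyl-2-hydroxy-5-methyl-2-(propan-2-yl)cyclopentyl]-3-methylbut-3-en-1-yl 4-methoxybenzoate
Product: 12 (1S)-1-[(1S,2R,5S)-2-hydroxy-5-[(1R)-1-hydroxyprop-2-en-1-yl]-5-methyl-2-(propan-2-yl)cyclopentyl]-3-methylbut-3-en-1-yl 4-methoxybenzoate
Conditions: divinylzinc (3 equiv; from CH2=CHMgBr and ZnCl2 in Et2O, MgBrCl removed with 1,4-dioxane), (2R)-3-exo-morpholinoisoborneol [(+)-MIB] (10 mol %), toluene, 0 °C
Reagents that add atoms: divinylzinc, C=C[Zn]C=C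
Why: Amino-alcohol-catalysed enantioselective alkenylzinc addition (Oppolzer/Nugent type): the (+)-MIB–zinc complex delivers vinyl to the Re face of the aldehyde to give the 10R carbinol under catalyst control (substrate bias at the quaternary α-carbon is small), and the organozinc leaves the ester untouched.

Step 7
Reactants: 12 (1S)-1-[(1S,2R,5S)-2-hydroxy-5-[(1R)-1-hydroxyprop-2-en-1-yl]-5-methyl-2-(propan-2-yl)cyclopentyl]-3-methylbut-3-en-1-yl 4-methoxybenzoate
Product: 13 (3R,3aS,4S,8R,8aS)-3,8-dihydroxy-6,8a-dimethyl-3-(propan-2-yl)-1,2,3,3a,4,5,8,8a-octahydroazulen-4-yl 4-methoxybenzoate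
Conditions: second-generation Grubbs catalyst RuCl2(=CHPh)(PCy3)(H2IMes) (10 mol %), CH2Cl2 (0.005 M), 40 °C
Reagents that add atoms: none
Why: Ring-closing metathesis between the allylic-alcohol vinyl group and the 1,1-disubstituted alkene closes the seven-membered ring with the trisubstituted C-8=C-9 alkene; the two chains are trans on the cyclopentane, so the trans-fused hydroazulene forms and no stereocentre is touched.

Step 8
Reactants: 13 (3R,3aS,4S,8R,8aS)-3,8-dihydroxy-6,8a-dimethyl-3-(propan-2-yl)-1,2,3,3a,4,5,8,8a-octahydroazulen-4-yl 4-methoxybenzoate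
Product: 14 (3R,3aS,4S,8R,8aS)-3-hydroxy-6,8a-dimethyl-8-{[(2Z)-2-methylbut-2-enoyl]oxy}-3-(propan-2-yl)-1,2,3,3a,4,5,8,8a-octahydroazulen-4-yl 4-methoxybenzoate (CNP0168729.1)
Conditions: angelic acid (3 equiv), 2,4,6-Cl3C6H2COCl (3 equiv), Et3N, toluene, rt, 2 h; then 13, 80 °C
Reagents that add atoms: angelic acid [(2Z)-2-methylbut-2-enoic acid], C/C=C(/C)C(=O)O
Why: Yamaguchi esterification through the mixed 2,4,6-trichlorobenzoic anhydride, run without a nucleophilic amine catalyst, acylates the only secondary alcohol with retention at C-10 and keeps the Z geometry of the angelate (no isomerisation to tiglate).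

## Compound list

1 | 1,1-dimethoxypropan-2-one (pyruvaldehyde dimethyl acetal) | CC(=O)C(OC)OC | starting material
2 | (triphenylphosphoranylidene)acetaldehyde | O=CC=P(c1ccccc1)(c1ccccc1)c1ccccc1 | starting material
3 | (2E)-4,4-dimethoxy-3-methylbut-2-enal | COC(OC)/C(C)=C/C=O | intermediate
4 | 4-methylpent-1-en-3-one (isopropyl vinyl ketone) | C=CC(=O)C(C)C | starting material
5 | carbene-bound homoenolate (extended Breslow intermediate): (2E)-1-[(5aS,10bR)-2-mesityl-5a,10b-dihydro-4H,6H-indeno[2,1-b][1,2,4]triazolo[4,3-d][1,4]oxazin-1(2H)-ylidene]-4,4-dimethoxy-3-methylbut-2-en-1-ol | COC(OC)/C(C)=C/C(O)=C1N(c2c(C)cc(C)cc2C)N=C2CO[C@H]3Cc4ccccc4[C@H]3N12 | intermediate (not isolated)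
6 | acyl azolium alkoxide: zwitterion of (5aS,10bR)-2-mesityl-1-{[(1R,2S,5R)-2-(dimethoxymethyl)-2-methyl-5-oxido-5-(propan-2-yl)cyclopentyl]carbonyl}-5a,10b-dihydro-4H,6H-indeno[2,1-b][1,2,4]triazolo[4,3-d][1,4]oxazin-2-ium | COC(OC)[C@@]1(C)CC[C@@]([O-])(C(C)C)[C@@H]1C(=O)c1[n+](-c2c(C)cc(C)cc2C)nc2CO[C@H]3Cc4ccccc4[C@H]3n12 | intermediate (not isolated)
7 | (1R,2S,5R)-2-(dimethoxymethyl)-2-methyl-5-(propan-2-yl)-6-oxabicyclo[3.2.0]heptan-7-one (lactone carbonyl cis to the C-2 methyl, trans to the dimethoxymethyl group) | COC(OC)[C@@]1(C)CC[C@]2(C(C)C)OC(=O)[C@H]12 | intermediate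
8 | (1R,2S,5R)-2-(dimethoxymethyl)-5-hydroxy-2-methyl-5-(propan-2-yl)cyclopentane-1-carbaldehyde (held in the flask as its iBu2Al alkoxide) | COC(OC)[C@@]1(C)CC[C@@](O)(C(C)C)[C@@H]1C=O | intermediate (not isolated)
9 | (1S)-1-[(1S,2S,5R)-2-(dimethoxymethyl)-5-hydroxy-2-methyl-5-(propan-2-yl)cyclopentyl]-3-methylbut-3-en-1-ol | COC(OC)[C@@]1(C)CC[C@@](O)(C(C)C)[C@@H]1[C@@H](O)CC(C)=C | intermediate
10 | (1S)-1-[(1S,2S,5R)-2-(dimethoxymethyl)-5-hydroxy-2-methyl-5-(propan-2-yl)cyclopentyl]-3-methylbut-3-en-1-yl 4-methoxybenzoate | COC(OC)[C@@]1(C)CC[C@@](O)(C(C)C)[C@@H]1[C@@H](OC(=O)c1ccc(OC)cc1)CC(C)=C | intermediate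
11 | (1S)-1-[(1S,2R,5S)-5-formyl-2-hydroxy-5-methyl-2-(propan-2-yl)cyclopentyl]-3-methylbut-3-en-1-yl 4-methoxybenzoate | O=C[C@@]1(C)CC[C@@](O)(C(C)C)[C@@H]1[C@@H](OC(=O)c1ccc(OC)cc1)CC(C)=C | intermediate
12 | (1S)-1-[(1S,2R,5S)-2-hydroxy-5-[(1R)-1-hydroxyprop-2-en-1-yl]-5-methyl-2-(propan-2-yl)cyclopentyl]-3-methylbut-3-en-1-yl 4-methoxybenzoate | C=C[C@@H](O)[C@@]1(C)CC[C@@](O)(C(C)C)[C@@H]1[C@@H](OC(=O)c1ccc(OC)cc1)CC(C)=C | intermediate
13 | (3R,3aS,4S,8R,8aS)-3,8-dihydroxy-6,8a-dimethyl-3-(propan-2-yl)-1,2,3,3a,4,5,8,8a-octahydroazulen-4-yl 4-methoxybenzoate (6α-anisoyloxy-dauc-8-ene-4β,10α-diol) | O[C@@H]1C=C(C)C[C@H](OC(=O)c2ccc(OC)cc2)[C@@H]2[C@]1(C)CC[C@@]2(O)C(C)C | intermediate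
14 | (3R,3aS,4S,8R,8aS)-3-hydroxy-6,8a-dimethyl-8-{[(2Z)-2-methylbut-2-enoyl]oxy}-3-(propan-2-yl)-1,2,3,3a,4,5,8,8a-octahydroazulen-4-yl 4-methoxybenzoate (10α-angeloyloxy-6α-anisoyloxy-dauc-8-en-4β-ol, CNP0168729.1) | C/C=C(/C)C(=O)O[C@@H]1C=C(C)C[C@H](OC(=O)c2ccc(OC)cc2)[C@@H]2[C@]1(C)CC[C@@]2(O)C(C)C | target

## Step count and risk

Total steps: 8. Longest linear sequence: 8 (1 → 14).

The three steps most likely to fail:

Step 2 (carbene annulation). The risks are loss of methoxide from 5, acyl-anion (Stetter-type) addition to 4, oligomerisation of 4, and a stalled aldol–lactonisation. The fallback splits the bond construction in two and sets out from 3 and 4. The same carbene catalyst is run in THF/MeOH, so that the homoenolate adduct is intercepted by methanol as the open-chain keto ester methyl (3S)-3-(dimethoxymethyl)-3,7-dimethyl-6-oxooctanoate F1. LiOH in THF/H2O gives the keto acid (3S)-3-(dimethoxymethyl)-3,7-dimethyl-6-oxooctanoic acid F2. A nucleophile-catalysed aldol–lactonisation of F2 (2-chloro-1-methylpyridinium iodide, iPr2NEt, 4-(pyrrolidin-1-yl)pyridine, CH2Cl2, rt) then closes the cyclopentane and the β-lactone through an acylammonium enolate. This comes back to the route at 7.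

Step 3 (one-pot partial reduction and methallylation). The risks are over-reduction of the strained lactone and retro-aldol loss of 8. The fallback sets out from 7. Exhaustive reduction with LiBH4 (THF, 0 °C) gives the diol (1R,2S,3S)-3-(dimethoxymethyl)-2-(hydroxymethyl)-3-methyl-1-(propan-2-yl)cyclopentan-1-ol F3. Its primary alcohol alone is oxidised (2,2,6,6-tetramethylpiperidin-1-oxyl, PhI(OAc)2, CH2Cl2) to the isolated β-hydroxy aldehyde, so the route is rejoined at 8. Aldehyde 8 is then treated with excess 2-methylallylmagnesium chloride at −78 °C (magnesium chelate, same facial sense) to give 9.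

Step 6 (catalytic vinylzinc addition). The risks are low rate on the neopentylic aldehyde and erosion of selectivity by the zinc alkoxide of the C-4 hydroxyl. The fallback sets out from 11. Vinylmagnesium bromide (THF, −78 °C) gives the carbinol as a C-10 epimer mixture, 1-[2-hydroxy-5-(1-hydroxyprop-2-en-1-yl)-5-methyl-2-(propan-2-yl)cyclopentyl]-3-methylbut-3-en-1-yl 4-methoxybenzoate F4. Dess–Martin periodinane oxidises it to the vinyl ketone (1S)-1-[(1S,2R,5S)-2-hydroxy-5-methyl-5-(prop-2-enoyl)-2-(propan-2-yl)cyclopentyl]-3-methylbut-3-en-1-yl 4-methoxybenzoate F5. Corey–Bakshi–Shibata reduction of F5 (catecholborane, (S)-1-methyl-3,3-diphenyltetrahydro-1H,3H-pyrrolo[1,2-c][1,3,2]oxazaborole, toluene, −78 °C; the tertiary alkyl group acts as the large group and vinyl as the small group) gives the 10R alcohol. This comes back to the route at 12.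

Further compounds
F1 | step 2 | methyl (3S)-3-(dimethoxymethyl)-3,7-dimethyl-6-oxooctanoate | COC(OC)[C@@](C)(CCC(=O)C(C)C)CC(=O)OC
F2 | step 2 | (3S)-3-(dimethoxymethyl)-3,7-dimethyl-6-oxooctanoic acid | COC(OC)[C@@](C)(CCC(=O)C(C)C)CC(=O)O
F3 | step 3 | (1R,2S,3S)-3-(dimethoxymethyl)-2-(hydroxymethyl)-3-methyl-1-(propan-2-yl)cyclopentan-1-ol | COC(OC)[C@@]1(C)CC[C@@](O)(C(C)C)[C@@H]1CO
F4 | step 6 | (1S)-1-[(1S,2R,5S)-2-hydroxy-5-(1-hydroxyprop-2-en-1-yl)-5-methyl-2-(propan-2-yl)cyclopentyl]-3-methylbut-3-en-1-yl 4-methoxybenzoate, mixture of C-10 epimers | C=CC(O)[C@@]1(C)CC[C@@](O)(C(C)C)[C@@H]1[C@@H](OC(=O)c1ccc(OC)cc1)CC(C)=C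
F5 | step 6 | (1S)-1-[(1S,2R,5S)-2-hydroxy-5-methyl-5-(prop-2-enoyl)-2-(propan-2-yl)cyclopentyl]-3-methylbut-3-en-1-yl 4-methoxybenzoate | C=CC(=O)[C@@]1(C)CC[C@@](O)(C(C)C)[C@@H]1[C@@H](OC(=O)c1ccc(OC)cc1)CC(C)=C
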